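Prosogerin D is disconnected at O1–C2 and C4a–C5, which unfolds rings C and A into one open chain. Ring A has oxygen at C8a and C7 in the alternating polyketide pattern, hydrogen at C5 and methoxy at C6. A chain whose far end is an alpha-methoxy aldehyde acetal carries this pattern. One acid treatment should close the 4-pyranone from the aryl 1,3,5-triketone end and then join the pyranone carbon (future C4a) to the acetal carbon (future C5), aromatising ring A with the C7 hydroxyl free. The precursor is the linear 1-aryl-1,3,5,7-tetraketone ending in CH(OMe)CH(OMe)2, assembled from acetylacetone by two polyanion acylations.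

Key step: step 4

Remark (assumption): chain atoms C1 to C9 of the tetraketone become flavone atoms C2, C3, C4, C4a, C8a, C8, C7, C6 and C5. The polyketones are drawn as keto forms although largely enolised. The stereocentres of the ester (C2) and the tetraketone (C8) are racemic and vanish on aromatisation, so no stereocontrol is needed.

Step 1
Reactants: 1 pentane-2,4-dione (acetylacetone); 2 methyl 3,4,5-trimethoxybenzoate
Product: 4 1-(3,4,5-trimethoxyphenyl)hexane-1,3,5-trione, via dilithium acetylacetone dianion 3 (not isolated)
Conditions: 1 (2.2 equiv), LiN(iPr)2 (4.4 equiv), THF, 0 °C; then 2 (1.0 equiv), 0 °C to rt; cold 1 M HCl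
Reagents that add atoms: none
Why: Claisen-type acylation of a 1,3-diketone dianion, in which the terminal carbanion of 3 is the most nucleophilic site, the aroyl ester cannot enolise, and the second equivalent of dianion takes up the acidic proton of the first-formed triketone so that the reaction should not stall.

Step 2
Reactants: 5 methyl methoxyacetate; 6 methyl formate
Product: 8 racemic methyl 2,3,3-trimethoxypropanoate, via sodium formyl ester enolate 7 (not isolated)
Conditions: NaOMe (1.1 equiv), 6 (2 equiv), THF, 0 °C to rt; then HCl (2.5 equiv), anhydrous MeOH, 0 °C to rt; neutralise, distil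
Reagents that add atoms: methanol, CO
Why: Crossed Claisen formylation (methyl formate cannot enolise and is the better electrophile) followed by acid-catalysed acetalisation of the liberated formyl ester in excess methanol; the C2 stereocentre forms without control, which is harmless because it ends as planar C6 of ring A.

Step 3
Reactants: 4 1-(3,4,5-trimethoxyphenyl)hexane-1,3,5-trione; 8 racemic methyl 2,3,3-trimethoxypropanoate
Product: 10 racemic 8,9,9-trimethoxy-1-(3,4,5-trimethoxyphenyl)nonane-1,3,5,7-tetraone, via trilithium triketone trianion 9 (not isolated)
Conditions: 4 (2.0 equiv), LiN(iPr)2 (6.0 equiv), THF, 0 °C; then 8 (1.0 equiv), −78 to 0 °C; cold 1 M HCl to pH 4; quick filtration through acid-washed silica, used at once (spare 4 recovered)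
Reagents that add atoms: none
Why: Claisen-type acylation of a 1,3,5-triketone trianion at its terminal methylene carbanion, the established entry to 1,3,5,7-tetraketones, in which the acetal is inert to base, the product stays shielded from aldol folding as its polyenolate until the cold acid quench, and the spare trianion absorbs the extra acidic proton of the tetraketone.

Step 4
Reactants: 10 racemic 8,9,9-trimethoxy-1-(3,4,5-trimethoxyphenyl)nonane-1,3,5,7-tetraone
Product: 12 Prosogerin D, via aryl pyranone keto acetal 11 (not isolated)
Conditions: p-TsOH (dried, 1.5 equiv), PhMe, 60 °C; then reflux, Dean–Stark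
Reagents that add atoms: none
Why: Proposed new method: acid should first cyclodehydrate the aryl 1,3,5-triketone end of 10 (the enol oxygen on chain C5 adds to the protonated aryl ketone C1 in a 6-exo-trig closure and water is lost), giving pyranone 11 with O1–C2 in place, after which the acetal, slow to ionise because of its alpha-methoxy and beta-keto neighbours, gives an oxocarbenium ion (or the derived beta-methoxy enone) at chain C9 that is captured by chain C4 of the pyranone, the future C4a, in a 6-(enolendo)-exo-trig closure forming C4a–C5. Loss of the second methanol and tautomerisation of the C7 ketone then aromatise ring A with 6-OMe and free 7-OH. The closest known reaction types are the acid cyclodehydration of aryl 1,3,5-triketones to 2-aryl-4-pyranones and aromatising condensations in which the carbon of a beta-keto acetal becomes an unsubstituted ring CH (formal [3+3] benzannulations of bis-silyl dienol ethers, Bradsher- and Pomeranz–Fritsch-type acetal cyclodehydrations). No stereocentre is created and the racemic C8 centre of 10 becomes planar C6. The step needs the pyranone to close over C1/C3/C5 and not over C3/C5/C7 or through the C5 oxygen onto the aldehyde carbon; aryl conjugation, the branched C7 terminus and the sluggish acetal should favour this, and if C4a–C5 forms first the resulting 2-hydroxyaryl 1,3-diketone closes to the same flavone.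

Compound list
1 | pentane-2,4-dione (acetylacetone) | CC(=O)CC(C)=O | starting material
2 | methyl 3,4,5-trimethoxybenzoate | COC(=O)c1cc(OC)c(OC)c(OC)c1 | starting material
3 | dilithium dianion of pentane-2,4-dione (not isolated) | [Li+].[Li+].C=C([O-])C=C(C)[O-] | intermediate
4 | 1-(3,4,5-trimethoxyphenyl)hexane-1,3,5-trione | COc1cc(C(=O)CC(=O)CC(C)=O)cc(OC)c1OC | intermediate
5 | methyl methoxyacetate | COCC(=O)OC | starting material
6 | methyl formate | COC=O | starting material
7 | sodium enolate of methyl 2-methoxy-3-oxopropanoate (not isolated, double-bond geometry undefined) | COC(=O)C(OC)=C[O-].[Na+] | intermediate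
8 | racemic methyl 2,3,3-trimethoxypropanoate | COC(OC)C(OC)C(=O)OC | intermediate
9 | trilithium trianion of 1-(3,4,5-trimethoxyphenyl)hexane-1,3,5-trione (not isolated) | [Li+].[Li+].[Li+].C=C([O-])C=C([O-])C=C([O-])c1cc(OC)c(OC)c(OC)c1 | intermediate
10 | racemic 8,9,9-trimethoxy-1-(3,4,5-trimethoxyphenyl)nonane-1,3,5,7-tetraone | COc1cc(C(=O)CC(=O)CC(=O)CC(=O)C(OC)C(OC)OC)cc(OC)c1OC | intermediate
11 | racemic 2-(3,4,4-trimethoxy-2-oxobutyl)-6-(3,4,5-trimethoxyphenyl)-4H-pyran-4-one (not isolated) | COc1cc(-c2cc(=O)cc(CC(=O)C(OC)C(OC)OC)o2)cc(OC)c1OC | intermediate
12 | Prosogerin D (7-hydroxy-6-methoxy-2-(3,4,5-trimethoxyphenyl)-4H-chromen-4-one) | COc1cc2c(=O)cc(-c3cc(OC)c(OC)c(OC)c3)oc2cc1O | target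

Total step count: 4. Longest linear sequence: 3 steps (step 1 or step 2, then steps 3 and 4).

Steps most likely to fail

Step 4 (proposed new method). Several things may go wrong:
- The pyranone may close over the inner triketone (C3/C5/C7).
- The C5 enol oxygen may cyclise onto the ionised acetal carbon.
- The chain may fold by aldol reaction between C2 and C7.
- The protonated pyranone may attack the deactivated oxocarbenium ion too slowly.

The first three divert the chain into products that cannot form C4a–C5. The fallback uses only known chemistry, sets out from 2 and comes back at 12. Purchased 4-methoxybenzene-1,3-diol F1 is C-acetylated para to one hydroxyl and ortho to the other (AcOH, BF3·OEt2, 90 °C, Friedel–Crafts acylation) to 1-(2,4-dihydroxy-5-methoxyphenyl)ethanone F2. Its lithium polyanion (LiN(SiMe3)2, 4 equiv, THF, −78 °C to rt) undergoes Claisen condensation with ester 2 to give 1-(2,4-dihydroxy-5-methoxyphenyl)-3-(3,4,5-trimethoxyphenyl)propane-1,3-dione F3, the diketone of a Baker–Venkataraman flavone synthesis. H2SO4 in AcOH at 100 °C should cyclodehydrate it to 12.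

Step 3. The strongly basic trianion may deprotonate ester 8 at its alpha position, with beta-elimination of methoxide, in place of acylation. The free tetraketone may also fold prematurely during quench and purification. The fallback sets out from 4 and comes back at 11. Cold concentrated H2SO4 (0 °C) cyclodehydrates 4 to 2-methyl-6-(3,4,5-trimethoxyphenyl)-4H-pyran-4-one F4. Its methyl group is deprotonated (LiN(SiMe3)2, 2.2 equiv, THF, −78 °C) and the less basic lateral anion is acylated with 8 to give 11. Compound 11 is then taken through the reflux stage of step 4 to 12. This fallback also fixes the pyranone regiochemistry before the aldehyde is unmasked.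

Step 1. Proton exchange between the first-formed triketone and unreacted dianion, or O-aroylation, may leave conversion incomplete. The fallback sets out from 2 and comes back at 4. Claisen condensation of 2 with acetone (NaH, THF, reflux) gives 1-(3,4,5-trimethoxyphenyl)butane-1,3-dione F5. Its dianion (LiN(iPr)2, 2.2 equiv, THF, 0 °C) is acetylated at the terminal methyl with N-methoxy-N-methylacetamide to give 4.

Further compounds
F1 | step 4 | 4-methoxybenzene-1,3-diol (purchased) | COc1ccc(O)cc1O
F2 | step 4 | 1-(2,4-dihydroxy-5-methoxyphenyl)ethanone | COc1cc(C(C)=O)c(O)cc1O
F3 | step 4 | 1-(2,4-dihydroxy-5-methoxyphenyl)-3-(3,4,5-trimethoxyphenyl)propane-1,3-dione | COc1cc(C(=O)CC(=O)c2cc(OC)c(OC)c(OC)c2)c(O)cc1O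
F4 | step 3 | 2-methyl-6-(3,4,5-trimethoxyphenyl)-4H-pyran-4-one | Cc1cc(=O)cc(-c2cc(OC)c(OC)c(OC)c2)o1
F5 | step 1 | 1-(3,4,5-trimethoxyphenyl)butane-1,3-dione | COc1cc(C(=O)CC(C)=O)cc(OC)c1OC
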